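The runs were computed with made-up constants; noise was put on by code.

Early in a run target climbs, in Monday's from 1.7 % at 0.333 min to 10.7 % at 2.00 min, and from then on it holds near that level while starting material goes on falling.

| flask | starting material | gas phase | protic impurity | remark | time |
|---|---|---|---|---|---|
| Friday's | 0.28 M | 170 mM (held) | 0.020 M | run made earlier |  |
| Monday's | 0.28 M | 170 mM (held) | 0.031 M | run made earlier |  |
| Tuesday's | 0.14 M | 170 mM (held) | 0.014 M | run made earlier |  |
| flask | 0.28 M | 170 mM (held) | 0.0140 M |  | 5.0 min |

- Friday's (time / min: target / %, starting material / %): 0.833: 6.0, 87.5; 1.50: 10.4, 78.5; 2.50: 11.2, 64.3; 3.00: 13.8, 61.3; 4.00: 11.1, 48.9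
- Monday's (time / min: target / %, starting material / %): 0.333: 1.7, 96.7; 0.667: 4.7, 93.0; 1.00: 6.6, 86.0; 2.00: 10.7, 71.9; 4.00: 12.3, 49.8
- Tuesday's (time / min: target / %, starting material / %): 0.333: 2.8, 97.1; 0.667: 7.7, 90.2; 1.00: 8.8, 83.1; 2.00: 14.2, 65.1; 4.00: 11.8, 36.6

(standard deviation of a reading: 1 percentage point)

- in percentages every species weighs as the starting material in it: one homo dimer counts as two
- at the start none of the gas is dissolved
- the analysis behind the earlier runs scatters by 1 percentage point, standard deviation
- reactions considered so far: gas phase <-> dissolved gas; starting material + dissolved gas -> target; dissolved gas + target -> over-reacted product; dissolved gas + protic impurity -> quenched reagent; 2 starting material -> homo dimer; target <-> isomer of the product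

- how much target there is at 5.0 min, in percent of the starting material charged
- concentration of dissolved gas in solution at 5.0 min, in percent of saturation

You asked for a quick number. Dissolved gas is shared between starting material, which makes target, and target, which it over-reacts. Leaving the isomer aside, target stops climbing at a crossing, where starting material over target equals the over-reaction ratio, the number of times faster target takes dissolved gas than starting material does at equal concentration. Taking Monday's reading at 4.00 min as that plateau, I read the ratio as 4.05, with the scatter of those readings in it. Carrying Monday's fall from 2.00 min to 4.00 min on by one more minute at the same first-order pace gives 41.4 % starting material in this flask at 5.0 min, and dividing by the ratio gives my figure of 10.2 % target.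

Your forecast says 10.8 % target, just above my figure, and 38 % of saturation, on the view that the runs' slowing with charge “points to gas-transfer limitation”. For saturation I have no figure of my own from these readings.

The flask gives 12.0 % target and 7.12 % of saturation.

    gas phase ⇌ dissolved gas, rate k1*(csat - [dissolved gas]) (kL = 0.00443 s⁻¹)
    starting material + dissolved gas → target (k = 0.252 M⁻¹ s⁻¹)
    dissolved gas + target → over-reacted product (k = 0.773 M⁻¹ s⁻¹)
    dissolved gas + protic impurity → quenched reagent (k = 0.781 M⁻¹ s⁻¹)
    2 starting material → homo dimer (k = 0.00179 M⁻¹ s⁻¹)
    target ⇌ isomer of the product (K = 1.28, k = 0.00636 s⁻¹)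

That saturation is 0.0121 M dissolved gas. The over-reaction costs this flask 24 percentage points of target: with that step taken away it ends at 35.6 % target. Held to the ratio, the flask's 40.4 % starting material gives 9.98 %, below its 12.0 % target. In the neighbour flask with 0.17 M starting material, 30.1 % starting material gives 7.43 %, also below its 11.1 % target, and that flask holds 39.2 % over-reacted product.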